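The runs are simulated for an exercise, noise included.

Does the average chain in the flask reach 20 units by 10 d? I begin with how many chains there are.

| flask | X | Q | L | remark | time |
|---|---|---|---|---|---|
| south-west | 0.050 M | 2.5 mM | 3.7 mM | run made earlier |  |
| north-west | 0.050 M | 10 mM | 3.7 mM | run made earlier |  |
| east | 0.050 M | 5 mM | 1.9 mM | run made earlier |  |
| flask | 0.050 M | 5.0 mM | 3.7 mM |  | 10 d |

| run | time / d | J / % | X / % |
|---|---|---|---|
| south-west | 2.08 | 3.3 | 97.9 |
| south-west | 4.00 | 3.5 | 96.5 |
| south-west | 6.00 | 6.7 | 93.6 |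
| south-west | 8.00 | 8.5 | 91.5 |
| south-west | 10.0 | 9.3 | 90.9 |
| south-west | 12.0 | 11.0 | 89.6 |
| north-west | 1.04 | 39.3 | 59.3 |
| north-west | 1.67 | 55.7 | 42.3 |
| north-west | 2.50 | 68.4 | 28.4 |
| north-west | 4.00 | 78.0 | 16.6 |
| north-west | 8.00 | 81.6 | 7.6 |
| north-west | 12.0 | 83.4 | 4.8 |
| east | 1.04 | 22.1 | 78.4 |
| east | 3.00 | 51.8 | 46.6 |
| east | 6.00 | 69.6 | 26.8 |
| east | 8.00 | 72.4 | 22.6 |
| east | 12.0 | 76.1 | 18.7 |

(scatter of a reading: 0.5 percentage points)

- whether the average number of monomer units in a chain (chains begun, living or dead) reaches 20 by 10 d (no / yes)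
- average number of monomer units in a chain (chains begun, living or dead) at 10 d

- the average divides the monomer in chains by the number of chains begun, living and dead together
- the earlier runs do not show the number of chains; that part of a forecast is a guess

The first readings give first-order slopes in X. The north-west run falls at 0.502 /d on an excess of Q over L of 6.30 mM, and the east run at 0.234 /d on 3.10 mM. The south-west run, with L above Q, leaks at 0.0102 /d. So I read L as a scavenger taking Q one for one, and I carry the chains begun in the flask, the excess c(Q) − c(L) = 1.30 mM.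

Start slope of the flask, scaled from north-west: 0.104 /d

J wanted, as a share of the X charged: 52.0 %

The east shortfall in X + J reads 2.60 mM at 12.0 d, below its excess, so I allow one J lost per chain begun, 2.60 % of the X charged in the flask.

Mean slope needed over 10 d: 0.0790 /d

That is 0.760 of the start slope. I expect the curve to bend as chains die. The mean slope of the east run over 8.00 d reads 0.795 of its first slope, with J at 72.4 % by then, against the 52.0 % wanted in the flask. Borrowing that share, I reckon X in the flask at 43.9 % at 10 d and the average at 20.6.

The forecast says no, with 19: “just under 20, so this is a close call”. My reckoning stands higher and says yes.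

The flask answers yes, with 21.2 at 10 d.

    X + Z → J + Z, rate k1*[Z]*[X] (k = 4.00 /M/h)
    X + G → Z + J (k = 9.00 /M/h)
    Z + J → D (k = 0.260 /M/h)
    Q ⇌ G (K = 1.90, k = 0.230 /h)
    G + L → E (k = 4200 /M/h)

The length passes 20 at 8.38 d, with 53.5 % of X reacted, against the 52.0 % I reckoned as J wanted. Dividing J in the flask at 10 d, 55.2 %, by the carried excess gives 21.2 units. The same division on the east run, with its excess of 3.10 mM and J of 76.1 % at 12.0 d, gives 12.3 units.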